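**Strategy.** Ring A (C1 aryloxy, C2 isopropyl, C4 methoxy, C5 methyl) is not derived from a phenol but grown onto the oxygen of ring B. Its C1–C2 and C5–C6 bonds are cut back to a 3-carbomethoxy-2-pyrone and an aryl ethynyl ether. One inverse-demand Diels–Alder/decarboxylation forms both bonds and the whole benzene ring, turning the alkynyl ether into the hindered diaryl ether. It exploits the fact that the C2 isopropyl carbon lies ortho to the C1 ether oxygen, where the pyrone's activating ester is delivered. The precursor is the terminal ynol ether of a thymol-derived catechol monobenzyl ether; the ester later becomes the isopropyl group.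

Key step: step 9

Assumption: ring A is the aryloxy ring and ring B the phenol ring (ether oxygen on C1', hydroxyl C2', isopropyl C3', methoxy C5', methyl C6'); the target is achiral, so no stereocentre has to be set.

Step 1
Reactants: 1 methoxyacetone; 2 dimethyl methoxymethylenemalonate
Product: 5 methyl 5-methoxy-6-methyl-2-oxo-2H-pyran-3-carboxylate, via lithium enolate 3 (not isolated), via alkylidene malonate 4 (not isolated)
Conditions: LiN(iPr)2 (1.05 equiv), THF, −78 °C; then 2, −78 °C → rt; aq. HCl
Reagents that add atoms: none
Why: Deprotonation of 1 at the methoxy-bearing methylene, its more acidic α-position, should give the lithium-chelated Z-enolate 3, whose conjugate addition–elimination on the alkoxymethylene malonate gives 4 and whose enol oxygen then lactonises onto one ester (ketone enolate/alkoxymethylenemalonate 2-pyrone annulation).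

Step 2
Reactants: 6 thymol
Product: 7 4-bromothymol (4-bromo-2-isopropyl-5-methylphenol)
Conditions: NBS, MeCN, 0 °C → rt
Reagents that add atoms: N-bromosuccinimide, O=C1CCC(=O)N1Br
Why: Electrophilic aromatic bromination of the phenol should go para to the hydroxyl group, the most activated and least hindered open position.

Step 3
Reactants: 7 4-bromothymol
Product: 8 4-methoxythymol (2-isopropyl-4-methoxy-5-methylphenol)
Conditions: NaOMe (excess), CuI (cat.), MeOH/DMF, 110 °C
Reagents that add atoms: sodium methoxide, [Na+].[O-]C
Why: Copper-catalysed Ullmann-type methoxylation replaces the aryl bromide by methoxide and tolerates the free phenol, which is present as its sodium phenoxide.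

Step 4
Reactants: 8 4-methoxythymol
Product: 10 2-hydroxy-3-isopropyl-5-methoxy-6-methylbenzaldehyde, via salicyl alcohol 9 (not isolated)
Conditions: MgCl2, Et3N, (CH2O)n, MeCN, reflux; aq. HCl
Reagents that add atoms: paraformaldehyde (formaldehyde), C=O
Why: Magnesium phenoxide-directed ortho-formylation delivers formaldehyde to the only free position ortho to the phenol through a chelated transition state, and the benzylic alkoxide of 9 is oxidised to the aldehyde by hydride transfer to a second formaldehyde.

Step 5
Reactants: 10 2-hydroxy-3-isopropyl-5-methoxy-6-methylbenzaldehyde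
Product: 11 2-(benzyloxy)-3-isopropyl-5-methoxy-6-methylbenzaldehyde
Conditions: BnBr, K2CO3, DMF, 60 °C
Reagents that add atoms: benzyl bromide, BrCc1ccccc1
Why: Williamson etherification caps the hydroxyl that must end up free in the target with a group that should survive the peracid, organolithium and Grignard steps and is removed by the final hydrogenation.

Step 6
Reactants: 11 2-(benzyloxy)-3-isopropyl-5-methoxy-6-methylbenzaldehyde
Product: 13 2-(benzyloxy)-3-isopropyl-5-methoxy-6-methylphenol, via aryl formate 12 (not isolated)
Conditions: mCPBA, CH2Cl2, 0 °C → rt; then K2CO3 (cat.), MeOH, rt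
Reagents that add atoms: meta-chloroperbenzoic acid, OOC(=O)c1cccc(Cl)c1
Why: Because the ortho oxygen is already etherified, the aldehyde is oxidised with a peracid in a Baeyer–Villiger (Dakin-type) reaction, in which the electron-rich ortho-alkoxy aryl group migrates in preference to hydride to give formate 12, and mild methanolysis releases the phenol.

Step 7
Reactants: 13 2-(benzyloxy)-3-isopropyl-5-methoxy-6-methylphenol; 14 trichloroethylene
Product: 16 2-(benzyloxy)-1-{[(E)-1,2-dichlorovinyl]oxy}-3-isopropyl-5-methoxy-6-methylbenzene, via dichloroacetylene 15 (not isolated)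
Conditions: K2CO3, DMF, 70 °C
Reagents that add atoms: none
Why: Base-mediated dehydrochlorination of 14 generates dichloroacetylene 15, to which the phenoxide adds in anti fashion to give the E-1,2-dichlorovinyl ether (nucleophilic addition to a haloalkyne, the first half of the dichlorovinyl ether route to ynol ethers).

Step 8
Reactants: 16 2-(benzyloxy)-1-{[(E)-1,2-dichlorovinyl]oxy}-3-isopropyl-5-methoxy-6-methylbenzene
Product: 19 2-(benzyloxy)-1-(ethynyloxy)-3-isopropyl-5-methoxy-6-methylbenzene, via chloroethynyl ether 17 (not isolated), via lithium acetylide 18 (not isolated)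
Conditions: n-BuLi (2.5 equiv), Et2O, −78 → −40 °C; MeOH, −78 °C; cold neutral work-up, used at once
Reagents that add atoms: none
Why: n-BuLi removes the vinylic proton and chloride is lost to give chloroalkyne 17, chlorine–lithium exchange gives acetylide 18 and methanol protonates it (dehydrohalogenation/halogen–metal exchange route to terminal ynol ethers); the benzyl ether should be inert at −78 °C and the product, shielded by its two ortho substituents, is taken on immediately.

Step 9
Reactants: 5 methyl 5-methoxy-6-methyl-2-oxo-2H-pyran-3-carboxylate; 19 2-(benzyloxy)-1-(ethynyloxy)-3-isopropyl-5-methoxy-6-methylbenzene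
Product: 21 methyl 2-[2-(benzyloxy)-3-isopropyl-5-methoxy-6-methylphenoxy]-5-methoxy-4-methylbenzoate, via bicyclic lactone 20 (not isolated)
Conditions: 5 (2 equiv), PhMe (0.1 M), 100 °C, sealed tube, Ar
Reagents that add atoms: none
Why: The electron-poor diene of 5 (C3=C4–C5=C6, lowered in energy by the C3 ester and the lactone carbonyl) and the electron-rich alkyne of 19 should combine in an inverse-electron-demand Diels–Alder reaction to give the bridged 2-oxabicyclo[2.2.2]octadienone 20, which loses CO2 by retro-[4+2] cycloreversion to give arene 21 directly. The closest known reaction type is the thermal cycloaddition–decarboxylation of 3-carbomethoxy-2-pyrones with enol ethers, ketene acetals, ynamines and other donor-substituted π-systems to give benzoates. Ring A is closed by an intermolecular, concerted but asynchronous [4+2] cycloaddition in which the two alkyne carbons are joined to pyrone C3 and C6, so the new bonds are C1–C2 and C5–C6 of ring A. No stereocentre remains, because the two bridgehead centres of racemic 20 become planar on aromatisation. The step needs regioselectivity: the largest HOMO coefficient of the ynol ether lies on its terminal CH carbon and the largest LUMO coefficient of the ester-bearing diene on pyrone C6, so the terminal carbon bonds to C6 and the oxygen-bearing carbon to C3, placing the aryloxy group next to the ester. The C5 methoxy and C6 methyl groups make the pyrone less electrophilic, so heating is expected; the aryl ynol ether has no β-hydrogen for retro-ene loss of ketene and both its ortho positions are blocked, and it should survive when used fresh, dilute and with excess pyrone.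

Step 10
Reactants: 21 methyl 2-[2-(benzyloxy)-3-isopropyl-5-methoxy-6-methylphenoxy]-5-methoxy-4-methylbenzoate
Product: 23 2-{2-[2-(benzyloxy)-3-isopropyl-5-methoxy-6-methylphenoxy]-5-methoxy-4-methylphenyl}propan-2-ol, via methyl ketone 22 (not isolated)
Conditions: MeMgBr (4 equiv), THF, 0 °C → rt; aq. NH4Cl
Reagents that add atoms: methylmagnesium bromide, C[Mg]Br
Why: Double Grignard addition to the methyl ester, through ketone 22, should give the tertiary benzylic alcohol, since no other electrophilic group is present.

Step 11
Reactants: 23 2-{2-[2-(benzyloxy)-3-isopropyl-5-methoxy-6-methylphenoxy]-5-methoxy-4-methylphenyl}propan-2-ol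
Product: 26 6-isopropyl-2-(2-isopropyl-4-methoxy-5-methylphenoxy)-4-methoxy-3-methylphenol (CNP0271085.0), via debenzylated carbinol 24 (not isolated), via isopropenyl phenol 25 (not isolated)
Conditions: H2 (3 atm), Pd/C, HCl (cat.), EtOH, rt
Reagents that add atoms: none
Why: Palladium-catalysed hydrogenolysis cleaves the benzyl ether, and acid-promoted ionisation of the tertiary benzylic alcohol to the α-methylstyrene 25 followed by alkene hydrogenation gives the isopropyl group; both positions of ring B ortho to the ether oxygen are substituted, so the benzylic cation cannot close a xanthene ring.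

**Compound list**

1 | methoxyacetone (1-methoxypropan-2-one) | COCC(C)=O | starting material
2 | dimethyl methoxymethylenemalonate | COC=C(C(=O)OC)C(=O)OC | starting material
3 | lithium (Z)-1-methoxyprop-1-en-2-olate, not isolated | CO/C=C(/C)O[Li] | intermediate
4 | dimethyl 2-(2-methoxy-3-oxobutylidene)malonate, racemic, not isolated | COC(=O)C(=CC(OC)C(C)=O)C(=O)OC | intermediate
5 | methyl 5-methoxy-6-methyl-2-oxo-2H-pyran-3-carboxylate | COC(=O)C1=CC(OC)=C(C)OC1=O | intermediate
6 | thymol (2-isopropyl-5-methylphenol) | CC(C)c1ccc(C)cc1O | starting material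
7 | 4-bromothymol (4-bromo-2-isopropyl-5-methylphenol) | CC(C)c1cc(Br)c(C)cc1O | intermediate
8 | 4-methoxythymol (2-isopropyl-4-methoxy-5-methylphenol) | CC(C)c1cc(OC)c(C)cc1O | intermediate
9 | 2-(hydroxymethyl)-6-isopropyl-4-methoxy-3-methylphenol, not isolated | CC(C)c1cc(OC)c(C)c(CO)c1O | intermediate
10 | 2-hydroxy-3-isopropyl-5-methoxy-6-methylbenzaldehyde | CC(C)c1cc(OC)c(C)c(C=O)c1O | intermediate
11 | 2-(benzyloxy)-3-isopropyl-5-methoxy-6-methylbenzaldehyde | CC(C)c1cc(OC)c(C)c(C=O)c1OCc1ccccc1 | intermediate
12 | 2-(benzyloxy)-3-isopropyl-5-methoxy-6-methylphenyl formate, not isolated | CC(C)c1cc(OC)c(C)c(OC=O)c1OCc1ccccc1 | intermediate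
13 | 2-(benzyloxy)-3-isopropyl-5-methoxy-6-methylphenol | CC(C)c1cc(OC)c(C)c(O)c1OCc1ccccc1 | intermediate
14 | trichloroethylene | ClC=C(Cl)Cl | starting material
15 | dichloroacetylene, not isolated | ClC#CCl | intermediate
16 | 2-(benzyloxy)-1-{[(E)-1,2-dichlorovinyl]oxy}-3-isopropyl-5-methoxy-6-methylbenzene | Cl/C=C(/Cl)Oc1c(C)c(OC)cc(C(C)C)c1OCc1ccccc1 | intermediate
17 | 2-(benzyloxy)-1-[(chloroethynyl)oxy]-3-isopropyl-5-methoxy-6-methylbenzene, not isolated | ClC#COc1c(C)c(OC)cc(C(C)C)c1OCc1ccccc1 | intermediate
18 | lithium [2-(benzyloxy)-3-isopropyl-5-methoxy-6-methylphenoxy]acetylide, not isolated | [Li]C#COc1c(C)c(OC)cc(C(C)C)c1OCc1ccccc1 | intermediate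
19 | 2-(benzyloxy)-1-(ethynyloxy)-3-isopropyl-5-methoxy-6-methylbenzene | C#COc1c(C)c(OC)cc(C(C)C)c1OCc1ccccc1 | intermediate
20 | methyl 8-[2-(benzyloxy)-3-isopropyl-5-methoxy-6-methylphenoxy]-6-methoxy-1-methyl-3-oxo-2-oxabicyclo[2.2.2]octa-5,7-diene-4-carboxylate, racemic, not isolated | COC(=O)C12C=C(OC)C(C)(OC1=O)C=C2Oc1c(C)c(OC)cc(C(C)C)c1OCc1ccccc1 | intermediate
21 | methyl 2-[2-(benzyloxy)-3-isopropyl-5-methoxy-6-methylphenoxy]-5-methoxy-4-methylbenzoate | COC(=O)c1cc(OC)c(C)cc1Oc1c(C)c(OC)cc(C(C)C)c1OCc1ccccc1 | intermediate
22 | 1-{2-[2-(benzyloxy)-3-isopropyl-5-methoxy-6-methylphenoxy]-5-methoxy-4-methylphenyl}ethan-1-one, not isolated | CC(=O)c1cc(OC)c(C)cc1Oc1c(C)c(OC)cc(C(C)C)c1OCc1ccccc1 | intermediate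
23 | 2-{2-[2-(benzyloxy)-3-isopropyl-5-methoxy-6-methylphenoxy]-5-methoxy-4-methylphenyl}propan-2-ol | CC(C)(O)c1cc(OC)c(C)cc1Oc1c(C)c(OC)cc(C(C)C)c1OCc1ccccc1 | intermediate
24 | 2-[2-(2-hydroxy-3-isopropyl-5-methoxy-6-methylphenoxy)-5-methoxy-4-methylphenyl]propan-2-ol, not isolated | CC(C)(O)c1cc(OC)c(C)cc1Oc1c(C)c(OC)cc(C(C)C)c1O | intermediate
25 | 6-isopropyl-4-methoxy-2-[4-methoxy-5-methyl-2-(prop-1-en-2-yl)phenoxy]-3-methylphenol, not isolated | C=C(C)c1cc(OC)c(C)cc1Oc1c(C)c(OC)cc(C(C)C)c1O | intermediate
26 | 6-isopropyl-2-(2-isopropyl-4-methoxy-5-methylphenoxy)-4-methoxy-3-methylphenol (CNP0271085.0) | COc1cc(C(C)C)c(Oc2c(C)c(OC)cc(C(C)C)c2O)cc1C | target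

**Step count.** Total: 11 steps. Longest linear sequence: 10 steps (thymol 6 to target 26, steps 2–11); pyrone 5 is made in one step in a side branch.

**Steps most likely to fail**

Step 9 (cycloaddition). The donor-substituted pyrone may react so slowly that the ynol ether is consumed by thermal oligomerisation or adventitious hydration before it is trapped. The fallback builds the diaryl ether by a copper-catalysed Ullmann coupling instead. It sets out from phenol 13. Purchased methyl 3-methoxy-4-methylbenzoate F1 is brominated para to its methoxy group (NBS, MeCN, rt) to give methyl 2-bromo-5-methoxy-4-methylbenzoate F2. Coupling of 13 with F2 (CuI, picolinic acid, K3PO4, DMSO, 90 °C), helped by the ortho ester, should give benzoate 21, where the route is rejoined.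

Step 8 (ynol ether formation). Excess n-BuLi may metalate the benzylic methylene and trigger a Wittig rearrangement, or the terminal ynol ether may hydrate or oligomerise during work-up. The fallback avoids alkyllithium reagents and sets out from phenol 13. Iridium-catalysed O-vinylation with vinyl acetate ([Ir(cod)Cl]2, Na2CO3, PhMe, 100 °C) should give 2-(benzyloxy)-3-isopropyl-5-methoxy-6-methyl-1-(vinyloxy)benzene F3. Addition of Br2 (CH2Cl2, −78 °C) gives the 1,2-dibromoethyl ether F4. Double dehydrobromination with NaNH2 in NH3/THF, passing through the (Z)-2-bromovinyl ether F5 without isolation, followed by NH4Cl quench, returns ynol ether 19.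

Step 1 (pyrone annulation). Competing enolisation of methoxyacetone at its methyl group would lead to the regioisomeric 6-(methoxymethyl) pyrone. The fallback fixes the regiochemistry before the malonate is introduced and sets out from 1. Condensation with N,N-dimethylformamide dimethyl acetal (neat, 100 °C) proceeds under equilibrating conditions at the more acidic methoxy-bearing methylene and should give (Z)-4-(dimethylamino)-3-methoxybut-3-en-2-one F6. Addition–elimination of sodium dimethyl malonate (NaH, THF, reflux) displaces dimethylamine and gives the dienolate of 4. Acidification and warming (TsOH, PhMe) lactonises it to pyrone 5, where the route is rejoined.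

**Further compounds**

F1 | step 9 | methyl 3-methoxy-4-methylbenzoate (purchased) | COC(=O)c1ccc(C)c(OC)c1
F2 | step 9 | methyl 2-bromo-5-methoxy-4-methylbenzoate | COC(=O)c1cc(OC)c(C)cc1Br
F3 | step 8 | 2-(benzyloxy)-3-isopropyl-5-methoxy-6-methyl-1-(vinyloxy)benzene | C=COc1c(C)c(OC)cc(C(C)C)c1OCc1ccccc1
F4 | step 8 | 2-(benzyloxy)-1-(1,2-dibromoethoxy)-3-isopropyl-5-methoxy-6-methylbenzene (racemic) | BrCC(Br)Oc1c(C)c(OC)cc(C(C)C)c1OCc1ccccc1
F5 | step 8 | 2-(benzyloxy)-1-{[(Z)-2-bromovinyl]oxy}-3-isopropyl-5-methoxy-6-methylbenzene | Br/C=C\Oc1c(C)c(OC)cc(C(C)C)c1OCc1ccccc1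
F6 | step 1 | (Z)-4-(dimethylamino)-3-methoxybut-3-en-2-one | CN(C)/C=C(\OC)C(C)=O
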